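**Strategy.** With ring A as C1 (side chain)–C2–C3–C4 (methyl)–C5 (spiro), ring B as C5–C10 (C8 methyl, C9 acyloxy) and the side chain as C11, C12, everything rests on the C4–C5 bond. Because spiro C5 lies two bonds from the C9 oxygen and carries methyl-bearing C4, it is unmasked as the electrophilic β-position of a ring B enone. In the iminium ion of 3-[(1R,2S)-1-hydroxy-2-methylcyclobutyl]cyclohex-2-enone, C4 shifts from carbinol C1 to C5. This one strain-driven vinylogous α-ketol rearrangement builds ring A, the quaternary centre and two differentiated ketones (C1, C9). The precursor is assembled from (S)-2-methylcyclobutanone and a masked 3-lithiocyclohexenone.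

Key step: step 8

Remark on numbering: target locants are used for all spiro compounds; where a CIP descriptor at C1, C4 or C5 changes between intermediates, only substituent priorities change and the geometry set in step 8 is kept.
Assumption: the cinchona amine that delivers the drawn C5 configuration is taken as the catalyst matched to the (1R,2S)-cyclobutanol.
Design note: C1 and C11 are set together by a [3,3] shift from a C3 oxygen placed anti to the C4 methyl, so neither centre depends on the facial course of a hydrogenation beside the spiro carbon.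

Step 1
Reactants: 1 ethyl (S)-lactate
Product: 2 ethyl (2S)-2-(oxan-2-yloxy)propanoate (both acetal epimers)
Conditions: 3,4-dihydro-2H-pyran, PPTS (cat.), CH2Cl2, rt
Reagents that add atoms: 3,4-dihydro-2H-pyran, C1=COCCC1
Why: Acid-catalysed addition of the hydroxyl to the enol ether (tetrahydropyranyl acetal formation) should mask the alcohol against the Grignard reagent of step 2 without touching the stereocentre.

Step 2
Reactants: 2 ethyl (2S)-2-(oxan-2-yloxy)propanoate
Product: 3 1-[(1S)-1-(oxan-2-yloxy)ethyl]cyclopropan-1-ol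
Conditions: EtMgBr (2.5 equiv), Ti(Oi-Pr)4 (0.3 equiv), THF, 0 °C → rt
Reagents that add atoms: ethylmagnesium bromide, CC[Mg]Br
Why: Kulinkovich cyclopropanation, in which the titanacyclopropane formed from EtMgBr and Ti(Oi-Pr)4 adds twice to the ester carbonyl, should give the 1-substituted cyclopropanol, and the non-enolising conditions leave the α-alkoxy stereocentre intact.

Step 3
Reactants: 3 1-[(1S)-1-(oxan-2-yloxy)ethyl]cyclopropan-1-ol
Product: 4 1-[(1S)-1-hydroxyethyl]cyclopropan-1-ol
Conditions: PPTS (cat.), MeOH, 40 °C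
Reagents that add atoms: none
Why: Acid-catalysed transacetalisation to methanol should remove the tetrahydropyranyl group under conditions too mild to open the cyclopropanol.

Step 4
Reactants: 4 1-[(1S)-1-hydroxyethyl]cyclopropan-1-ol
Product: 6 (2S)-2-methylcyclobutan-1-one, via secondary mesylate 5 (not isolated)
Conditions: MsCl (1.1 equiv), Et3N, CH2Cl2, −10 °C → rt
Reagents that add atoms: none
Why: Selective sulfonylation of the secondary hydroxyl sets off a semipinacol ring expansion (cyclopropylcarbinyl to cyclobutanone) in which a ring CH2 migrates anti to the leaving mesylate, so the carbinol carbon is inverted and the (S)-lactate centre becomes the (S)-configured α-carbon of the ketone.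

Step 5
Reactants: 7 cyclohexane-1,3-dione
Product: 8 3-bromocyclohex-2-en-1-one
Conditions: PPh3, Br2, Et3N, CH2Cl2, 0 °C → rt
Reagents that add atoms: bromine, BrBr
Why: Activation of the enol oxygen of the vinylogous acid by Ph3PBr2 and addition–elimination by bromide is the standard conversion of a 1,3-dione into a 3-bromo enone.

Step 6
Reactants: 8 3-bromocyclohex-2-en-1-one
Product: 9 7-bromo-1,4-dioxaspiro[4.5]dec-6-ene
Conditions: ethylene glycol, p-TsOH (cat.), benzene, reflux, Dean–Stark
Reagents that add atoms: ethane-1,2-diol, OCCO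
Why: Acid-catalysed ketalisation with azeotropic removal of water should protect the carbonyl and give the known allylic ketal that serves as a β-acylvinyl anion equivalent.

Step 7
Reactants: 9 7-bromo-1,4-dioxaspiro[4.5]dec-6-ene; 6 (2S)-2-methylcyclobutan-1-one
Product: 12 3-[(1R,2S)-1-hydroxy-2-methylcyclobutyl]cyclohex-2-en-1-one, via vinyllithium 10 (not isolated), via ketal carbinol 11 (not isolated)
Conditions: t-BuLi (2.1 equiv), Et2O, −78 °C; then 6, −78 °C; then 0.5 M HCl, THF, 0 °C
Reagents that add atoms: water, O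
Why: Bromine–lithium exchange and 1,2-addition of the vinyllithium to the strained ketone from the face anti to its 2-methyl group should set the carbinol centre with hydroxyl cis to methyl, and hydrolysis of the allylic ketal on acidic work-up unveils the conjugated enone.

Step 8
Reactants: 12 3-[(1R,2S)-1-hydroxy-2-methylcyclobutyl]cyclohex-2-en-1-one
Product: 13 (4S,5S)-4-methylspiro[4.5]decane-1,9-dione
Conditions: 9-amino-9-deoxy-epi-quinine or 9-amino-9-deoxy-epi-quinidine (20 mol%, pseudoenantiomer chosen for the 5S configuration), N-Boc-phenylglycine (40 mol%, enantiomer matched to the amine), CCl4, 40 °C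
Reagents that add atoms: none
Why: Condensation of the primary amine with the C9 carbonyl gives an iminium ion that makes C5 electrophilic; the cyclobutanol C1–C4 bond, held parallel to the π system, migrates to C5 while C1 becomes a carbonyl, and hydrolysis of the resulting enamine releases the C9 ketone. The closest known reaction type is the amine-catalysed asymmetric vinylogous α-ketol (semipinacol-type) rearrangement of 3-(1-hydroxycyclobutyl)cyclohex-2-enones to spiro[4.5]decane diketones. Ring A closes by a suprafacial 1,2-alkyl shift, a four-to-five ring expansion and not an exo or endo cyclisation, driven by loss of cyclobutane strain and gain of the C1 carbonyl. The new quaternary centre C5 is set by the iminium face that C4 reaches: the chiral amine salt selects the rotamer about C1–C5 with the hydroxyl on the C10 side, and the substrate reinforces it because the C4 methyl then sits over the vinylic C10–H and not over the C6 methylene, while C4 itself migrates with retention. The step needs C4 to migrate in preference to C2, which the higher substitution (better migratory aptitude) of C4 secures.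

Step 9
Reactants: 13 (4S,5S)-4-methylspiro[4.5]decane-1,9-dione
Product: 14 (4S,5S)-9,9-(ethylenedioxy)-4-methylspiro[4.5]decan-1-one
Conditions: ethylene glycol (1.2 equiv), PPTS (cat.), benzene, reflux, Dean–Stark
Reagents that add atoms: ethane-1,2-diol, OCCO
Why: Chemoselective ketalisation should take place only at the ring B cyclohexanone, because the ring A carbonyl is flanked by the quaternary C5 and its ketal would be severely congested.

Step 10
Reactants: 14 (4S,5S)-9,9-(ethylenedioxy)-4-methylspiro[4.5]decan-1-one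
Product: 16 (4S,5S)-9,9-(ethylenedioxy)-4-methylspiro[4.5]dec-2-en-1-one, via trimethylsilyl enol ether 15 (not isolated)
Conditions: LiN(i-Pr)2, THF, −78 °C; Me3SiCl; then Pd(OAc)2 (1.1 equiv), MeCN, rt
Reagents that add atoms: none
Why: Saegusa–Ito dehydrogenation: C2 is the only enolisable position of the C1 ketone, and the silyl enol ether should be oxidised by divalent palladium through an oxa-π-allyl complex and β-hydride elimination to the cyclopentenone.

Step 11
Reactants: 16 (4S,5S)-9,9-(ethylenedioxy)-4-methylspiro[4.5]dec-2-en-1-one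
Product: 17 (2S,3S,4R,5S)-2,3-epoxy-9,9-(ethylenedioxy)-4-methylspiro[4.5]decan-1-one (oxirane trans to the C4 methyl)
Conditions: 30% H2O2, NaOH (cat.), MeOH, 0 °C
Reagents that add atoms: hydrogen peroxide, OO
Why: Weitz–Scheffer nucleophilic epoxidation: hydroperoxide should add to C3 from the face anti to the neighbouring C4 methyl and the enolate closes on the same face, which places the oxirane trans to the methyl.

Step 12
Reactants: 17 (2S,3S,4R,5S)-2,3-epoxy-9,9-(ethylenedioxy)-4-methylspiro[4.5]decan-1-one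
Product: 18 (3R,4R,5R)-9,9-(ethylenedioxy)-4-methylspiro[4.5]dec-1-en-3-ol (hydroxyl trans to the C4 methyl)
Conditions: N2H4·H2O, AcOH (cat.), MeOH, 0 °C → rt
Reagents that add atoms: none
Why: Wharton transposition: the epoxy hydrazone should fragment with loss of N2 to the allylic alcohol, which moves the oxygen from C1 to C3 without touching the C3–O bond (anti to the methyl) and leaves C1 as an sp2 CH of a C1=C2 alkene.

Step 13
Reactants: 18 (3R,4R,5R)-9,9-(ethylenedioxy)-4-methylspiro[4.5]dec-1-en-3-ol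
Product: 19 (3R,4R,5R)-9,9-(ethylenedioxy)-4-methylspiro[4.5]dec-1-en-3-yl propanoate
Conditions: (EtCO)2O, Et3N, DMAP (cat.), CH2Cl2, rt
Reagents that add atoms: propanoic anhydride, CCC(=O)OC(=O)CC
Why: DMAP-catalysed acylation of the secondary allylic alcohol attaches the three carbons that become C11, its methyl and C12 as an ester placed for a [3,3] shift.

Step 14
Reactants: 19 (3R,4R,5R)-9,9-(ethylenedioxy)-4-methylspiro[4.5]dec-1-en-3-yl propanoate
Product: 22 (2S)-2-[(1R,4S,5S)-9,9-(ethylenedioxy)-4-methylspiro[4.5]dec-2-en-1-yl]propan-1-ol, via Z-silyl ketene acetal 20 (not isolated), via silyl ester 21 (not isolated)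
Conditions: LiN(i-Pr)2, THF/DMPU (4:1), −78 °C; t-BuMe2SiCl; −78 → 50 °C; then LiAlH4, THF, 0 °C
Reagents that add atoms: none
Why: Ireland–Claisen rearrangement: the C1–C11 bond should form suprafacially on the face that carried the C3 oxygen (anti to the C4 methyl), which fixes C1, while the Z ketene acetal reacting through the boat transition state typical of cycloalkenyl esters (hydrogen and not methyl or silyloxy under ring A) fixes C11, and the silyl ester is reduced in the same flask to the primary alcohol.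

Step 15
Reactants: 22 (2S)-2-[(1R,4S,5S)-9,9-(ethylenedioxy)-4-methylspiro[4.5]dec-2-en-1-yl]propan-1-ol
Product: 23 (2S)-2-[(1R,4S,5S)-9,9-(ethylenedioxy)-4-methylspiro[4.5]decan-1-yl]propan-1-ol
Conditions: H2 (1 atm), 10% Pd/C, EtOAc, rt
Reagents that add atoms: none
Why: Heterogeneous catalytic hydrogenation should saturate the disubstituted C2=C3 alkene, which creates no stereocentre and leaves the ketal untouched.

Step 16
Reactants: 23 (2S)-2-[(1R,4S,5S)-9,9-(ethylenedioxy)-4-methylspiro[4.5]decan-1-yl]propan-1-ol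
Product: 24 tert-butyl{(2S)-2-[(1R,4S,5S)-9,9-(ethylenedioxy)-4-methylspiro[4.5]decan-1-yl]propoxy}diphenylsilane
Conditions: t-BuPh2SiCl, imidazole, DMF, rt
Reagents that add atoms: tert-butyl(chloro)diphenylsilane, CC(C)(C)[Si](Cl)(c1ccccc1)c1ccccc1
Why: Silylation of the primary alcohol gives an ether robust enough for the aqueous acid, enolate and oxidation chemistry that follows in ring B.

Step 17
Reactants: 24 tert-butyl{(2S)-2-[(1R,4S,5S)-9,9-(ethylenedioxy)-4-methylspiro[4.5]decan-1-yl]propoxy}diphenylsilane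
Product: 25 (1R,4S,5S)-1-[(2S)-1-(tert-butyldiphenylsilyloxy)propan-2-yl]-4-methylspiro[4.5]decan-9-one
Conditions: 1 M HCl, THF, rt
Reagents that add atoms: water, O
Why: Acid-catalysed ketal hydrolysis should free the C9 ketone while the acid-stable tert-butyldiphenylsilyl ether stays in place.

Step 18
Reactants: 25 (1R,4S,5S)-1-[(2S)-1-(tert-butyldiphenylsilyloxy)propan-2-yl]-4-methylspiro[4.5]decan-9-one
Product: 26 (1R,4S,5S)-1-[(2S)-1-(tert-butyldiphenylsilyloxy)propan-2-yl]-4,8-dimethylspiro[4.5]decan-9-one (both C8 epimers)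
Conditions: LiN(i-Pr)2 (1.05 equiv), THF, −78 °C; MeI, −78 → −20 °C
Reagents that add atoms: iodomethane, CI
Why: Kinetic enolate alkylation: LiN(i-Pr)2 should deprotonate C8 and not the neopentyl C10 next to the spiro centre, and the new C8 centre needs no control because it becomes sp2 in step 19.

Step 19
Reactants: 26 (1R,4S,5S)-1-[(2S)-1-(tert-butyldiphenylsilyloxy)propan-2-yl]-4,8-dimethylspiro[4.5]decan-9-one
Product: 27 (1R,4S,5S)-1-[(2S)-1-(tert-butyldiphenylsilyloxy)propan-2-yl]-4,8-dimethylspiro[4.5]dec-7-en-9-one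
Conditions: IBX (2.5 equiv), DMSO/toluene (1:2), 70 °C
Reagents that add atoms: none
Why: IBX-mediated ketone dehydrogenation through the enol can only run toward C8–C7 because C10 is attached to the quaternary C5, and it should give the conjugated endocyclic 2-methyl enone.

Step 20
Reactants: 27 (1R,4S,5S)-1-[(2S)-1-(tert-butyldiphenylsilyloxy)propan-2-yl]-4,8-dimethylspiro[4.5]dec-7-en-9-one
Product: 28 (1R,4S,5S,9S)-1-[(2S)-1-(tert-butyldiphenylsilyloxy)propan-2-yl]-4,8-dimethylspiro[4.5]dec-7-en-9-ol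
Conditions: (R)-2-methyl-CBS-oxazaborolidine (0.3 equiv), BH3·SMe2, THF, −40 °C
Reagents that add atoms: none
Why: Corey–Bakshi–Shibata reduction: with the α-methylated alkene arm as the large group and the C10 methylene as the small one, the (R)-oxazaborolidine should deliver hydride to the carbonyl face that gives the (9S)-allylic alcohol under reagent control.

Step 21
Reactants: 28 (1R,4S,5S,9S)-1-[(2S)-1-(tert-butyldiphenylsilyloxy)propan-2-yl]-4,8-dimethylspiro[4.5]dec-7-en-9-ol; 29 3-phenylpropanoic acid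
Product: 30 (1R,4S,5S,9S)-1-[(2S)-1-(tert-butyldiphenylsilyloxy)propan-2-yl]-4,8-dimethylspiro[4.5]dec-7-en-9-yl 3-phenylpropanoate
Conditions: DCC, DMAP (cat.), CH2Cl2, 0 °C → rt
Reagents that add atoms: none
Why: Steglich esterification through the acylpyridinium ion should acylate the hindered secondary allylic alcohol with retention at C9.

Step 22
Reactants: 30 (1R,4S,5S,9S)-1-[(2S)-1-(tert-butyldiphenylsilyloxy)propan-2-yl]-4,8-dimethylspiro[4.5]dec-7-en-9-yl 3-phenylpropanoate
Product: 31 (1R,4S,5S,9S)-1-[(2S)-1-hydroxypropan-2-yl]-4,8-dimethylspiro[4.5]dec-7-en-9-yl 3-phenylpropanoate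
Conditions: HF·pyridine, pyridine, THF, 0 °C → rt
Reagents that add atoms: none
Why: Fluoride-driven desilylation under buffered, weakly acidic conditions should remove the silyl ether without acyl migration or ionisation of the allylic ester.

Step 23
Reactants: 31 (1R,4S,5S,9S)-1-[(2S)-1-hydroxypropan-2-yl]-4,8-dimethylspiro[4.5]dec-7-en-9-yl 3-phenylpropanoate
Product: 32 (1R,4S,5S,9S)-4,8-dimethyl-1-[(2S)-1-oxopropan-2-yl]spiro[4.5]dec-7-en-9-yl 3-phenylpropanoate
Conditions: Dess–Martin periodinane, NaHCO3, CH2Cl2, 0 °C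
Reagents that add atoms: none
Why: Dess–Martin oxidation under bicarbonate buffering should give the α-branched aldehyde without epimerising C11.

Step 24
Reactants: 33 3-methylfuran-2(5H)-one
Product: 34 tert-butyldimethyl[(3-methylfuran-2-yl)oxy]silane
Conditions: t-BuMe2SiOSO2CF3, Et3N, CH2Cl2, 0 °C
Reagents that add atoms: tert-butyldimethylsilyl trifluoromethanesulfonate, CC(C)(C)[Si](C)(C)OS(=O)(=O)C(F)(F)F
Why: O-Silylation of the butenolide dienolate (soft enolisation) should give the aromatic 2-silyloxyfuran, the usual vinylogous nucleophile.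

Step 25
Reactants: 32 (1R,4S,5S,9S)-4,8-dimethyl-1-[(2S)-1-oxopropan-2-yl]spiro[4.5]dec-7-en-9-yl 3-phenylpropanoate; 34 tert-butyldimethyl[(3-methylfuran-2-yl)oxy]silane
Product: 35 (1R,4S,5S,9S)-1-[(2S)-1-hydroxy-1-(4-methyl-5-oxo-2,5-dihydrofuran-2-yl)propan-2-yl]-4,8-dimethylspiro[4.5]dec-7-en-9-yl 3-phenylpropanoate (diastereomers at the carbinol and at the furanone sp3 carbon)
Conditions: BF3·OEt2 (1.1 equiv), CH2Cl2, −78 °C; then aq. NaHCO3
Reagents that add atoms: none
Why: Vinylogous Mukaiyama aldol addition: the silyloxyfuran should attack the BF3-activated aldehyde through its unsubstituted C5, which forms the bond between C12 and the butenolide, and the two new centres are of no consequence because both are lost in step 26.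

Step 26
Reactants: 35 (1R,4S,5S,9S)-1-[(2S)-1-hydroxy-1-(4-methyl-5-oxo-2,5-dihydrofuran-2-yl)propan-2-yl]-4,8-dimethylspiro[4.5]dec-7-en-9-yl 3-phenylpropanoate
Product: 37 (1R,4S,5S,9S)-4,8-dimethyl-1-[(2S,3Z)-3-(4-methyl-5-oxofuran-2(5H)-ylidene)propan-2-yl]spiro[4.5]dec-7-en-9-yl 3-phenylpropanoate (CNP0260277.1), via secondary mesylate 36 (not isolated)
Conditions: MsCl, Et3N, CH2Cl2, −20 °C → rt
Reagents that add atoms: none
Why: Mesylation followed by E1cB elimination through the butenolide γ-carbanion should give the exocyclic alkene, with the Z isomer favoured because it keeps the alkyl group syn to the ring oxygen and away from the C4–H of the furanone.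

**Compound list**

1 | ethyl (S)-lactate | CCOC(=O)[C@H](C)O | starting material
2 | ethyl (2S)-2-(oxan-2-yloxy)propanoate (acetal epimers) | CCOC(=O)[C@H](C)OC1CCCCO1 | intermediate
3 | 1-[(1S)-1-(oxan-2-yloxy)ethyl]cyclopropan-1-ol | C[C@H](OC1CCCCO1)C1(O)CC1 | intermediate
4 | 1-[(1S)-1-hydroxyethyl]cyclopropan-1-ol | C[C@H](O)C1(O)CC1 | intermediate
5 | (1S)-1-(1-hydroxycyclopropyl)ethyl methanesulfonate | C[C@H](OS(C)(=O)=O)C1(O)CC1 | intermediate (not isolated)
6 | (2S)-2-methylcyclobutan-1-one | O=C1CC[C@@H]1C | intermediate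
7 | cyclohexane-1,3-dione | O=C1CCCC(=O)C1 | starting material
8 | 3-bromocyclohex-2-en-1-one | O=C1CCCC(Br)=C1 | intermediate
9 | 7-bromo-1,4-dioxaspiro[4.5]dec-6-ene | BrC1=CC2(CCC1)OCCO2 | intermediate
10 | (1,4-dioxaspiro[4.5]dec-6-en-7-yl)lithium | [Li]C1=CC2(CCC1)OCCO2 | intermediate (not isolated)
11 | (1R,2S)-1-(1,4-dioxaspiro[4.5]dec-6-en-7-yl)-2-methylcyclobutan-1-ol | C1COC2(O1)CCCC(=C2)[C@@]1(O)CC[C@@H]1C | intermediate (not isolated)
12 | 3-[(1R,2S)-1-hydroxy-2-methylcyclobutyl]cyclohex-2-en-1-one | O=C1CCCC(=C1)[C@@]2(O)CC[C@@H]2C | intermediate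
13 | (4S,5S)-4-methylspiro[4.5]decane-1,9-dione | O=C1CC[C@H](C)[C@@]12CCCC(=O)C2 | intermediate
14 | (4S,5S)-9,9-(ethylenedioxy)-4-methylspiro[4.5]decan-1-one | O=C1CC[C@H](C)[C@@]12CCCC3(OCCO3)C2 | intermediate
15 | {[(4S,5S)-9,9-(ethylenedioxy)-4-methylspiro[4.5]dec-1-en-1-yl]oxy}trimethylsilane | C[Si](C)(C)OC1=CC[C@H](C)[C@@]12CCCC3(OCCO3)C2 | intermediate (not isolated)
16 | (4S,5S)-9,9-(ethylenedioxy)-4-methylspiro[4.5]dec-2-en-1-one | O=C1C=C[C@H](C)[C@@]12CCCC3(OCCO3)C2 | intermediate
17 | (2S,3S,4R,5S)-2,3-epoxy-9,9-(ethylenedioxy)-4-methylspiro[4.5]decan-1-one | O=C1[C@H]2O[C@H]2[C@H](C)[C@@]13CCCC4(OCCO4)C3 | intermediate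
18 | (3R,4R,5R)-9,9-(ethylenedioxy)-4-methylspiro[4.5]dec-1-en-3-ol | C1=C[C@@H](O)[C@H](C)[C@@]12CCCC3(OCCO3)C2 | intermediate
19 | (3R,4R,5R)-9,9-(ethylenedioxy)-4-methylspiro[4.5]dec-1-en-3-yl propanoate | C1=C[C@@H](OC(=O)CC)[C@H](C)[C@@]12CCCC3(OCCO3)C2 | intermediate
20 | (Z)-tert-butyldimethylsilyl ketene acetal of 19 (methyl cis to silyloxy) | C1=C[C@@H](O/C(O[Si](C)(C)C(C)(C)C)=C/C)[C@H](C)[C@@]12CCCC3(OCCO3)C2 | intermediate (not isolated)
21 | tert-butyldimethylsilyl (2S)-2-[(1R,4S,5S)-9,9-(ethylenedioxy)-4-methylspiro[4.5]dec-2-en-1-yl]propanoate | CC(C)(C)[Si](C)(C)OC(=O)[C@@H](C)[C@H]1C=C[C@H](C)[C@@]12CCCC3(OCCO3)C2 | intermediate (not isolated)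
22 | (2S)-2-[(1R,4S,5S)-9,9-(ethylenedioxy)-4-methylspiro[4.5]dec-2-en-1-yl]propan-1-ol | OC[C@@H](C)[C@H]1C=C[C@H](C)[C@@]12CCCC3(OCCO3)C2 | intermediate
23 | (2S)-2-[(1R,4S,5S)-9,9-(ethylenedioxy)-4-methylspiro[4.5]decan-1-yl]propan-1-ol | OC[C@@H](C)[C@H]1CC[C@H](C)[C@@]12CCCC3(OCCO3)C2 | intermediate
24 | tert-butyl{(2S)-2-[(1R,4S,5S)-9,9-(ethylenedioxy)-4-methylspiro[4.5]decan-1-yl]propoxy}diphenylsilane | CC(C)(C)[Si](c1ccccc1)(c1ccccc1)OC[C@@H](C)[C@H]1CC[C@H](C)[C@@]12CCCC3(OCCO3)C2 | intermediate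
25 | (1R,4S,5S)-1-[(2S)-1-(tert-butyldiphenylsilyloxy)propan-2-yl]-4-methylspiro[4.5]decan-9-one | CC(C)(C)[Si](c1ccccc1)(c1ccccc1)OC[C@@H](C)[C@H]1CC[C@H](C)[C@@]12CCCC(=O)C2 | intermediate
26 | (1R,4S,5S)-1-[(2S)-1-(tert-butyldiphenylsilyloxy)propan-2-yl]-4,8-dimethylspiro[4.5]decan-9-one (C8 epimers) | CC(C)(C)[Si](c1ccccc1)(c1ccccc1)OC[C@@H](C)[C@H]1CC[C@H](C)[C@@]12CCC(C)C(=O)C2 | intermediate
27 | (1R,4S,5S)-1-[(2S)-1-(tert-butyldiphenylsilyloxy)propan-2-yl]-4,8-dimethylspiro[4.5]dec-7-en-9-one | CC(C)(C)[Si](c1ccccc1)(c1ccccc1)OC[C@@H](C)[C@H]1CC[C@H](C)[C@@]12CC=C(C)C(=O)C2 | intermediate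
28 | (1R,4S,5S,9S)-1-[(2S)-1-(tert-butyldiphenylsilyloxy)propan-2-yl]-4,8-dimethylspiro[4.5]dec-7-en-9-ol | CC(C)(C)[Si](c1ccccc1)(c1ccccc1)OC[C@@H](C)[C@H]1CC[C@H](C)[C@@]12CC=C(C)[C@@H](O)C2 | intermediate
29 | 3-phenylpropanoic acid | OC(=O)CCc1ccccc1 | starting material
30 | (1R,4S,5S,9S)-1-[(2S)-1-(tert-butyldiphenylsilyloxy)propan-2-yl]-4,8-dimethylspiro[4.5]dec-7-en-9-yl 3-phenylpropanoate | CC(C)(C)[Si](c1ccccc1)(c1ccccc1)OC[C@@H](C)[C@H]1CC[C@H](C)[C@@]12CC=C(C)[C@@H](OC(=O)CCc3ccccc3)C2 | intermediate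
31 | (1R,4S,5S,9S)-1-[(2S)-1-hydroxypropan-2-yl]-4,8-dimethylspiro[4.5]dec-7-en-9-yl 3-phenylpropanoate | OC[C@@H](C)[C@H]1CC[C@H](C)[C@@]12CC=C(C)[C@@H](OC(=O)CCc3ccccc3)C2 | intermediate
32 | (1R,4S,5S,9S)-4,8-dimethyl-1-[(2S)-1-oxopropan-2-yl]spiro[4.5]dec-7-en-9-yl 3-phenylpropanoate | O=C[C@@H](C)[C@H]1CC[C@H](C)[C@@]12CC=C(C)[C@@H](OC(=O)CCc3ccccc3)C2 | intermediate
33 | 3-methylfuran-2(5H)-one | CC1=CCOC1=O | starting material
34 | tert-butyldimethyl[(3-methylfuran-2-yl)oxy]silane | Cc1ccoc1O[Si](C)(C)C(C)(C)C | intermediate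
35 | (1R,4S,5S,9S)-1-[(2S)-1-hydroxy-1-(4-methyl-5-oxo-2,5-dihydrofuran-2-yl)propan-2-yl]-4,8-dimethylspiro[4.5]dec-7-en-9-yl 3-phenylpropanoate (diastereomers) | CC1=CC(OC1=O)C(O)[C@@H](C)[C@H]1CC[C@H](C)[C@@]12CC=C(C)[C@@H](OC(=O)CCc3ccccc3)C2 | intermediate
36 | methanesulfonate of 35 at the side-chain carbinol | CC1=CC(OC1=O)C(OS(C)(=O)=O)[C@@H](C)[C@H]1CC[C@H](C)[C@@]12CC=C(C)[C@@H](OC(=O)CCc3ccccc3)C2 | intermediate (not isolated)
37 | (1R,4S,5S,9S)-4,8-dimethyl-1-[(2S,3Z)-3-(4-methyl-5-oxofuran-2(5H)-ylidene)propan-2-yl]spiro[4.5]dec-7-en-9-yl 3-phenylpropanoate (CNP0260277.1) | CC1=C/C(=C/[C@@H](C)[C@H]2CC[C@H](C)[C@@]23CC=C(C)[C@@H](OC(=O)CCc2ccccc2)C3)OC1=O | target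

**Step count and risk**

Total step count: 26. Longest linear sequence: 23 steps (steps 1–4, 7–23, 25 and 26, from ethyl (S)-lactate); steps 5–6 and step 24 are side branches.

The three steps most likely to fail:

1. Step 8. The shift may proceed with poor facial selectivity at C5 if the chiral iminium ion works against the rotamer preference of the substituted cyclobutanol. A less selective acid-promoted background shift, or migration of C2, may also compete. Fallback: the route sets out from 11, isolated after a neutral quench of step 7 in place of the acid hydrolysis. N-Bromosuccinimide with propylene oxide as acid scavenger in 2-propanol at −20 °C should trigger a bromonium-induced semipinacol ring expansion, with C4 migrating anti to bromine. This gives (4S,5S,10S)-10-bromo-9,9-(ethylenedioxy)-4-methylspiro[4.5]decan-1-one F1. Bu3SnH with AIBN in toluene at 80 °C then removes the bromine by radical reduction, and the fallback comes back to the route at 14.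

2. Step 12. Hydrazone formation at the hindered C1 carbonyl may be slow, so that opening of the oxirane by hydrazine or over-reduction during fragmentation takes over. Fallback: the route sets out from 14. KN(SiMe3)2 and PhNTf2 in THF at −78 °C should give (4S,5S)-9,9-(ethylenedioxy)-4-methylspiro[4.5]dec-1-en-1-yl trifluoromethanesulfonate F2. Formate reduction (Pd(OAc)2, PPh3, Bu3N, HCO2H, DMF, 60 °C) should convert it into (4S,5S)-9,9-(ethylenedioxy)-4-methylspiro[4.5]dec-1-ene F3. Allylic hydroxylation with SeO2 (cat.) and t-BuOOH in CH2Cl2 (ene reaction then [2,3] shift) should then oxidise C3, the only allylic CH2, from the face anti to the C4 methyl. The fallback comes back at 18.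

3. Step 14. C11 selectivity may erode through incomplete Z enolate geometry or leakage through the chair transition state, and bond formation at the neopentyl C1 may be slow enough for the ketene acetal to decompose. Fallback: the route sets out from 18 and separates the two centres.
   - Johnson–Claisen rearrangement (triethyl orthoacetate, cat. propanoic acid, xylene, 140 °C) fixes C1 alone and gives ethyl 2-[(1S,4S,5S)-9,9-(ethylenedioxy)-4-methylspiro[4.5]dec-2-en-1-yl]acetate F4.
   - LiOH in aqueous THF gives 2-[(1S,4S,5S)-9,9-(ethylenedioxy)-4-methylspiro[4.5]dec-2-en-1-yl]acetic acid F5.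
   - The pivaloyl mixed anhydride and lithiated (4S)-4-benzyl-1,3-oxazolidin-2-one give (4S)-4-benzyl-3-{2-[(1S,4S,5S)-9,9-(ethylenedioxy)-4-methylspiro[4.5]dec-2-en-1-yl]acetyl}-1,3-oxazolidin-2-one F6.
   - Auxiliary-controlled methylation (NaN(SiMe3)2, MeI, THF, −78 °C) sets C11 and gives (4S)-4-benzyl-3-{(2S)-2-[(1R,4S,5S)-9,9-(ethylenedioxy)-4-methylspiro[4.5]dec-2-en-1-yl]propanoyl}-1,3-oxazolidin-2-one F7.
   - LiBH4 in Et2O with one equivalent of MeOH cleaves the auxiliary, and the fallback comes back at 22.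

Further compounds
F1 | step 8 | (4S,5S,10S)-10-bromo-9,9-(ethylenedioxy)-4-methylspiro[4.5]decan-1-one | O=C1CC[C@H](C)[C@@]12CCCC3(OCCO3)[C@H]2Br
F2 | step 12 | (4S,5S)-9,9-(ethylenedioxy)-4-methylspiro[4.5]dec-1-en-1-yl trifluoromethanesulfonate | FC(F)(F)S(=O)(=O)OC1=CC[C@H](C)[C@@]12CCCC3(OCCO3)C2
F3 | step 12 | (4S,5S)-9,9-(ethylenedioxy)-4-methylspiro[4.5]dec-1-ene | C1=CC[C@H](C)[C@@]12CCCC3(OCCO3)C2
F4 | step 14 | ethyl 2-[(1S,4S,5S)-9,9-(ethylenedioxy)-4-methylspiro[4.5]dec-2-en-1-yl]acetate | CCOC(=O)C[C@H]1C=C[C@H](C)[C@@]12CCCC3(OCCO3)C2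
F5 | step 14 | 2-[(1S,4S,5S)-9,9-(ethylenedioxy)-4-methylspiro[4.5]dec-2-en-1-yl]acetic acid | OC(=O)C[C@H]1C=C[C@H](C)[C@@]12CCCC3(OCCO3)C2
F6 | step 14 | (4S)-4-benzyl-3-{2-[(1S,4S,5S)-9,9-(ethylenedioxy)-4-methylspiro[4.5]dec-2-en-1-yl]acetyl}-1,3-oxazolidin-2-one | O=C(C[C@H]1C=C[C@H](C)[C@@]12CCCC3(OCCO3)C2)N4[C@@H](Cc5ccccc5)COC4=O
F7 | step 14 | (4S)-4-benzyl-3-{(2S)-2-[(1R,4S,5S)-9,9-(ethylenedioxy)-4-methylspiro[4.5]dec-2-en-1-yl]propanoyl}-1,3-oxazolidin-2-one | O=C([C@@H](C)[C@H]1C=C[C@H](C)[C@@]12CCCC3(OCCO3)C2)N4[C@@H](Cc5ccccc5)COC4=O
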